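**Retrosynthetic overview**

1. Ring names: A = cyclopentane fused to the pyran; B = dihydropyran acetal; C = cyclopentane carrying C(CH3)(CO2CH3); D = cyclohexene (C + D = bicyclo[3.2.1]octene). The target comes from O-acylation of a lactol, made by iBu2AlH reduction of a dienol δ-lactone, made by dehydration of a tertiary allylic carbinol; ring B is carried as a δ-lactone from step 8 on.
2. Ring A is closed last, by a three-component Michael–Michael–alkylation: tricyclic lactone–enoate + CH2=CHSO2Ph + CH3I, then desulfonylation.
3. Enabling feature: the CH2–CH2 of ring A joins the ring A/ring B fusion CH (alpha to the acetal carbon, hence an enolate carbon while that carbon is a lactone C=O) to the ring A/ring C fusion CH (beta to the CO2CH3 on the neighbouring quaternary carbon of ring C, hence an enoate beta-carbon); the CH3 on that quaternary carbon is the quench of the enolate left behind.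
4. Ring B comes from sulfonium ylide epoxidation of the enone carbonyl and carboxylate opening; ring C from an ester aldol/dehydration across cis-1,3 positions of a cyclohexenone; ring D from an organocatalytic Michael addition/aldol condensation that sets the absolute configuration.
5. Order of ring formation: D (step 2), C (step 5), B (step 8), A (step 10).

Key step: step 10

Remark on the chemistry: centres that the route creates and erases again need no control. The carbinol carbon of 11–19 is drawn as the epimer expected from ylide attack on the carbonyl face beside the one-carbon bridge; the other epimer would pass through the same steps. The sulfonyl-bearing carbon of 15–17 and the C6/C7 centres of 7 and 8 are left undefined in the SMILES.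

**Route**

Step 1
Reactants: 1 methyl 4-oxobutanoate; 2 but-3-en-2-one (methyl vinyl ketone)
Product: 3 methyl (3R)-3-formyl-6-oxoheptanoate
Conditions: (R)-2-[diphenyl(trimethylsilyloxy)methyl]pyrrolidine (10 mol%), ethyl 3,4-dihydroxybenzoate (20 mol%), CH2Cl2, 4 °C
Reagents that add atoms: none
Why: Enamine-catalysed Michael addition in which the enone should approach the E-enamine on the face away from the diphenyl(silyloxy)methyl group, setting the (R) centre that becomes the CH bridgehead of rings C and D.

Step 2
Reactants: 3 methyl (3R)-3-formyl-6-oxoheptanoate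
Product: 4 methyl 2-[(1R)-4-oxocyclohex-2-en-1-yl]acetate
Conditions: TsOH·H2O (10 mol%), toluene, 80 °C
Reagents that add atoms: none
Why: Acid-catalysed intramolecular aldol condensation of the methyl ketone onto the aldehyde closes ring D, and the cyclisation should outpace enolisation of the aldehyde so that the centre (now gamma to the enone carbonyl) is kept.

Step 3
Reactants: 4 methyl 2-[(1R)-4-oxocyclohex-2-en-1-yl]acetate
Product: 5 methyl 2-[(1R,5Z)-5-(hydroxymethylidene)-4-oxocyclohex-2-en-1-yl]acetate
Conditions: LiN(iPr)2 (1.1 equiv), THF, −78 °C; CF3CH2OCHO; aq. NH4Cl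
Reagents that add atoms: 2,2,2-trifluoroethyl formate, O=COCC(F)(F)F
Why: Kinetic deprotonation of the enone at the alpha-prime CH2 and Claisen-type formylation install the carbon that becomes the ring A/ring C fusion CH; no stereocentre is formed.

Step 4
Reactants: 5 methyl 2-[(1R,5Z)-5-(hydroxymethylidene)-4-oxocyclohex-2-en-1-yl]acetate
Product: 6 tert-butyl 2-[(1R,5R)-1-formyl-5-(2-methoxy-2-oxoethyl)-2-oxocyclohex-3-en-1-yl]acetate
Conditions: BrCH2CO2tBu, K2CO3, NaI (10 mol%), acetone, 20 °C
Reagents that add atoms: tert-butyl bromoacetate, BrCC(=O)OC(C)(C)C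
Why: C-alkylation of the stabilised enolate of the 2-formyl ketone by the soft iodoacetate formed in situ creates the quaternary carbon, the electrophile entering anti to the CH2CO2CH3 arm so that the formyl group should end cis to it.

Step 5
Reactants: 6 tert-butyl 2-[(1R,5R)-1-formyl-5-(2-methoxy-2-oxoethyl)-2-oxocyclohex-3-en-1-yl]acetate
Product: 7 methyl (1R,5S)-1-(2-tert-butoxy-2-oxoethyl)-7-hydroxy-2-oxobicyclo[3.2.1]oct-3-ene-6-carboxylate (C6/C7 epimers)
Conditions: LiN(iPr)2 (2.1 equiv), THF, −78 °C; AcOH quench at −78 °C
Reagents that add atoms: none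
Why: Intramolecular aldol addition of the methyl ester enolate to the neighbouring non-enolisable, doubly activated aldehyde (5-exo-trig) closes ring C across the cis-1,3 positions and fixes the bicyclo[3.2.1]octane; the two new centres are removed in step 6.

Step 6
Reactants: 7 methyl (1R,5S)-1-(2-tert-butoxy-2-oxoethyl)-7-hydroxy-2-oxobicyclo[3.2.1]oct-3-ene-6-carboxylate
Product: 9 methyl (1R,5S)-1-(2-tert-butoxy-2-oxoethyl)-2-oxobicyclo[3.2.1]octa-3,6-diene-6-carboxylate, via mesylate 8 (not isolated)
Conditions: MsCl, Et3N, CH2Cl2, 0 °C; then DBU, 20 °C
Reagents that add atoms: none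
Why: Mesylation and E1cB elimination of the beta-mesyloxy ester give the enoate, and elimination can only run toward the ester-bearing carbon because the other neighbour is quaternary.

Step 7
Reactants: 9 methyl (1R,5S)-1-(2-tert-butoxy-2-oxoethyl)-2-oxobicyclo[3.2.1]octa-3,6-diene-6-carboxylate
Product: 10 2-[(1R,5S)-6-(methoxycarbonyl)-2-oxobicyclo[3.2.1]octa-3,6-dien-1-yl]acetic acid
Conditions: CF3CO2H/CH2Cl2 (1:4), 0 → 20 °C
Reagents that add atoms: none
Why: Acidolysis of the tert-butyl ester (loss of 2-methylpropene) should leave the methyl ester, enone and enoate untouched.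

Step 8
Reactants: 10 2-[(1R,5S)-6-(methoxycarbonyl)-2-oxobicyclo[3.2.1]octa-3,6-dien-1-yl]acetic acid
Product: 12 tricyclic hydroxy delta-lactone (rings B + C + D; tertiary allylic OH on the former ketone carbon), via potassium epoxy carboxylate 11 (not isolated)
Conditions: KN(SiMe3)2 (1.0 equiv), THF, −20 °C; Me2S=CH2 (1.3 equiv, from Me3S+ I− and KN(SiMe3)2), THF–DMSO, −10 → 20 °C; then 50 °C; aq. NH4Cl
Reagents that add atoms: trimethylsulfonium iodide, C[S+](C)C.[I-]
Why: Corey–Chaykovsky methylene transfer to the ketone carbonyl (1,2-addition, as usual for sulfonium ylides and enones) gives a spiro-epoxide whose CH2 is opened 6-exo-tet by the neighbouring carboxylate, closing ring B as a delta-lactone; the bridgehead arm is gauche to both substituents of the epoxide carbon, which suits a six-membered but not a five-membered lactone, and the new carbinol centre is erased in step 13.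

Step 9
Reactants: 12 tricyclic hydroxy delta-lactone
Product: 13 triethylsilyl ether of 12
Conditions: Et3SiOTf, 2,6-lutidine, CH2Cl2, −78 → 0 °C
Reagents that add atoms: triethylsilyl trifluoromethanesulfonate, CC[Si](CC)(CC)OS(=O)(=O)C(F)(F)F
Why: Silylation of the tertiary allylic alcohol with the silyl triflate prevents alkoxide formation and acyl transfer in step 10.

Step 10
Reactants: 13 triethylsilyl ether of 12
Product: 17 tetracyclic sulfone (rings A–D; ring B as delta-lactone; PhSO2 on the ring A carbon next to the A/C fusion CH), via lithium lactone enolate 14 (not isolated), via alpha-sulfonyl carbanion 15 (not isolated), via lithium ester enolate 16 (not isolated)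
Conditions: LiN(iPr)2 (1.05 equiv), THF, −78 °C; CH2=CHSO2Ph (1.0 equiv), −78 → −30 °C; MeI (5 equiv), DMPU, −78 → 0 °C
Reagents that add atoms: phenyl vinyl sulfone, C=CS(=O)(=O)c1ccccc1; iodomethane, CI
Why: The lithium enolate of the ring B lactone (14) adds to phenyl vinyl sulfone, the alpha-sulfonyl carbanion so formed (15) closes ring A by conjugate addition to the beta-carbon of the ring C enoate, and the ester enolate left behind (16) is methylated, so three C–C bonds, ring A and the quaternary C(CH3)CO2CH3 centre arise in one flask. The closest known reaction type is the Michael–Michael ring closure of enolates with vinyl sulfones as ethylene equivalents, followed by enolate alkylation. Ring A is the only ring closed, in the 5-exo-trig mode. The fusion CH next to the lactone carbonyl is fixed because only the adduct whose sulfonylethyl arm lies on the face of the enoate bridge can cyclise, the other epimer returning through enolate equilibration; the A/C fusion CH is fixed by attack on the exo face of the two-carbon bridge, the only trajectory that the three-atom tether and a cis-bicyclo[3.3.0]octane allow; the methyl should enter the ester enolate from the same exo face because the endo face lies under the three-carbon bridge, which leaves CO2CH3 endo as in the target. The step needs the lactone enolate to attack the vinyl sulfone once and not the internal enoate, which the quaternary bridgehead beside the enoate beta-carbon and the use of exactly one equivalent of sulfone at −78 °C before MeI should secure. The sulfonyl-bearing carbon is formed without control and is erased in step 11.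

Step 11
Reactants: 17 tetracyclic sulfone
Product: 18 tetracyclic silyloxy lactone (17 without the sulfonyl group)
Conditions: Na/Hg (6% Na), Na2HPO4, MeOH–THF, −20 °C
Reagents that add atoms: none
Why: Reductive desulfonylation (electron transfer, C–S cleavage, protonation by the buffer) replaces the sulfonyl group by hydrogen and erases the uncontrolled centre.

Step 12
Reactants: 18 tetracyclic silyloxy lactone
Product: 19 tetracyclic hydroxy lactone
Conditions: HF·pyridine, THF–pyridine, 0 °C
Reagents that add atoms: none
Why: Fluoride cleavage of the Si–O bond frees the tertiary allylic alcohol under buffered conditions that should leave lactone and ester intact.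

Step 13
Reactants: 19 tetracyclic hydroxy lactone
Product: 20 tetracyclic dienol lactone
Conditions: Burgess reagent (Et3N+–SO2–N−–CO2Me), toluene, 50 °C
Reagents that add atoms: none
Why: Burgess dehydration (syn-elimination through the sulfamate ester) can only take a hydrogen from the OCH2 group, since the other neighbours are quaternary or vinylic, and so gives the enol lactone conjugated with the ring D alkene.

Step 14
Reactants: 20 tetracyclic dienol lactone
Product: 21 lactol (OH trans to the adjacent ring A C–C bond)
Conditions: iBu2AlH (1.1 equiv), CH2Cl2, −78 °C; aq. potassium sodium tartrate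
Reagents that add atoms: none
Why: Half-reduction of the enol lactone, which is more electrophilic than the hindered methyl ester on the quaternary carbon (the nepetalactone-to-nepetalactol type of reduction), gives the lactol, which should settle as the anomer with OH trans to the neighbouring ring A bond as in related cyclopenta[c]pyranols.

Step 15
Reactants: 21 lactol
Product: 22 target (CNP0315847.1)
Conditions: 3-methylbutanoyl chloride, Et3N, DMAP (10 mol%), CH2Cl2, −20 → 0 °C
Reagents that add atoms: 3-methylbutanoyl chloride, CC(C)CC(Cl)=O
Why: DMAP-catalysed O-acylation of the hemiacetal hydroxyl does not break the C–O bond, so the acetal configuration of 21 is kept in the isovalerate.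

**Compound list**

1 | methyl 4-oxobutanoate | COC(=O)CCC=O | starting material
2 | but-3-en-2-one | CC(=O)C=C | starting material
3 | methyl (3R)-3-formyl-6-oxoheptanoate | COC(=O)C[C@H](C=O)CCC(C)=O | intermediate
4 | methyl 2-[(1R)-4-oxocyclohex-2-en-1-yl]acetate | COC(=O)C[C@@H]1C=CC(=O)CC1 | intermediate
5 | methyl 2-[(1R,5Z)-5-(hydroxymethylidene)-4-oxocyclohex-2-en-1-yl]acetate (enol form of the formyl ketone) | COC(=O)C[C@@H]1C=CC(=O)/C(=C\O)C1 | intermediate
6 | tert-butyl 2-[(1R,5R)-1-formyl-5-(2-methoxy-2-oxoethyl)-2-oxocyclohex-3-en-1-yl]acetate (formyl cis to the CH2CO2CH3 arm) | O=C[C@]1(CC(=O)OC(C)(C)C)C[C@H](CC(=O)OC)C=CC1=O | intermediate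
7 | methyl (1R,5S)-1-(2-tert-butoxy-2-oxoethyl)-7-hydroxy-2-oxobicyclo[3.2.1]oct-3-ene-6-carboxylate (C6/C7 epimers) | COC(=O)C1C(O)[C@]2(CC(=O)OC(C)(C)C)C[C@H]1C=CC2=O | intermediate
8 | C7 methanesulfonate of 7 (not isolated) | COC(=O)C1C(OS(C)(=O)=O)[C@]2(CC(=O)OC(C)(C)C)C[C@H]1C=CC2=O | intermediate
9 | methyl (1R,5S)-1-(2-tert-butoxy-2-oxoethyl)-2-oxobicyclo[3.2.1]octa-3,6-diene-6-carboxylate | COC(=O)C1=C[C@]2(CC(=O)OC(C)(C)C)C[C@H]1C=CC2=O | intermediate
10 | 2-[(1R,5S)-6-(methoxycarbonyl)-2-oxobicyclo[3.2.1]octa-3,6-dien-1-yl]acetic acid | COC(=O)C1=C[C@]2(CC(=O)O)C[C@H]1C=CC2=O | intermediate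
11 | potassium carboxylate of the spiro-epoxide at the former ketone carbon of 10 (not isolated) | [K+].COC(=O)C1=C[C@]2(CC(=O)[O-])C[C@H]1C=C[C@@]23CO3 | intermediate
12 | tricyclic hydroxy delta-lactone: bicyclo[3.2.1]octa-3,6-diene of 10 whose C2 carries OH and an OCH2 group esterified by the C1 acetic acid arm | COC(=O)C1=C[C@]2(CC(=O)OC3)C[C@H]1C=C[C@]23O | intermediate
13 | triethylsilyl ether of 12 | COC(=O)C1=C[C@]2(CC(=O)OC3)C[C@H]1C=C[C@]23O[Si](CC)(CC)CC | intermediate
14 | lithium enolate of the lactone of 13 (not isolated) | COC(=O)C1=C[C@]2(C=C(O[Li])OC3)C[C@H]1C=C[C@]23O[Si](CC)(CC)CC | intermediate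
15 | lithiated alpha-sulfonyl carbanion, Michael adduct of 14 and phenyl vinyl sulfone (not isolated) | COC(=O)C1=C[C@]2([C@@H](CC([Li])S(=O)(=O)c4ccccc4)C(=O)OC3)C[C@H]1C=C[C@]23O[Si](CC)(CC)CC | intermediate
16 | lithium ester enolate of the ring-A-closed tetracycle (not isolated) | COC(O[Li])=C1[C@@H]2C=C[C@@]3(O[Si](CC)(CC)CC)COC(=O)[C@@H]4CC(S(=O)(=O)c5ccccc5)[C@@H]1[C@]34C2 | intermediate
17 | tetracyclic sulfone: target skeleton with ring B as delta-lactone, C–OSiEt3 at the future enol ether carbon, PhSO2 on the ring A carbon next to the A/C fusion CH (epimers at that carbon) | COC(=O)[C@]1(C)[C@@H]2C=C[C@@]3(O[Si](CC)(CC)CC)COC(=O)[C@@H]4CC(S(=O)(=O)c5ccccc5)[C@@H]1[C@]34C2 | intermediate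
18 | tetracyclic silyloxy lactone (17 without the sulfonyl group) | COC(=O)[C@]1(C)[C@@H]2C=C[C@@]3(O[Si](CC)(CC)CC)COC(=O)[C@@H]4CC[C@@H]1[C@]34C2 | intermediate
19 | tetracyclic hydroxy lactone (18 without the silyl group) | COC(=O)[C@]1(C)[C@@H]2C=C[C@@]3(O)COC(=O)[C@@H]4CC[C@@H]1[C@]34C2 | intermediate
20 | tetracyclic dienol lactone (ring B enol lactone conjugated with the ring D alkene) | COC(=O)[C@]1(C)[C@@H]2C=CC3=COC(=O)[C@@H]4CC[C@@H]1[C@]34C2 | intermediate
21 | lactol from 20, OH trans to the adjacent ring A C–C bond | COC(=O)[C@]1(C)[C@@H]2C=CC3=CO[C@@H](O)[C@@H]4CC[C@@H]1[C@]34C2 | intermediate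
22 | CNP0315847.1, the 3-methylbutanoate of lactol 21 | COC(=O)[C@]1(C)[C@@H]2C=CC3=CO[C@@H](OC(=O)CC(C)C)[C@@H]4CC[C@@H]1[C@]34C2 | target

**Summary and risks**

Total step count: 15. Longest linear sequence: 15 steps (fully linear from 1 and 2).

Steps most likely to fail:

Step 10. Possible failures are a second addition of vinyl sulfone to one of the enolates, proton transfer that quenches the sulfonyl carbanion before ring closure, and methylation from the endo face. The fallback sets out from 13 and returns at 18. The lithium enolate of 13 would be alkylated with 1-chloro-2-iodoethane (LiN(iPr)2, THF–DMPU, −78 → −40 °C) to give the 2-chloroethyl lactone F1, with the arm on the face of the enoate bridge after base equilibration if needed. Halide exchange (NaI, acetone, reflux) would give the 2-iodoethyl lactone F2. Ring A would then be closed by a radical 5-exo cyclisation onto the enoate with SmI2 and HMPA in THF at −78 °C, and the samarium enolate formed by the second electron transfer would be quenched with MeI. This gives 18 directly and makes step 11 unnecessary.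

Step 14. Possible failures are ring–chain tautomerism of the dienol lactol with irreversible drift to an enal, over-reduction, and poor anomeric control carried into step 15. The fallback sets out from 19 and returns at 22. It sets the acetal before the diene exists. The saturated lactone of 19 would be reduced (iBu2AlH, 2.2 equiv, CH2Cl2, −78 °C) to the stable hydroxy lactol F3, whose anomers can equilibrate freely. The hemiacetal OH alone would be acylated (3-methylbutanoyl chloride, pyridine, DMAP), the tertiary carbinol staying free, to give the hydroxy acetal ester F4; a Mitsunobu esterification with 3-methylbutanoic acid would correct the wrong anomer. Burgess dehydration of F4 would then give 22.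

Step 8. Possible failures are methylene transfer to the enoate in place of the hindered, carboxylate-bearing ketone, incomplete carbonyl addition, and slow lactone-forming epoxide opening.

**Further compounds**

F1 | step 10 | 2-chloroethyl lactone: 13 alkylated at the lactone alpha-carbon, arm on the face of the enoate bridge | COC(=O)C1=C[C@]2([C@@H](CCCl)C(=O)OC3)C[C@H]1C=C[C@]23O[Si](CC)(CC)CC
F2 | step 10 | 2-iodoethyl lactone corresponding to F1 | COC(=O)C1=C[C@]2([C@@H](CCI)C(=O)OC3)C[C@H]1C=C[C@]23O[Si](CC)(CC)CC
F3 | step 14 | hydroxy lactol: 19 with the lactone carbonyl reduced to the hemiacetal | COC(=O)[C@]1(C)[C@@H]2C=C[C@@]3(O)CO[C@@H](O)[C@@H]4CC[C@@H]1[C@]34C2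
F4 | step 14 | hydroxy acetal ester: 3-methylbutanoate of F3 at the hemiacetal oxygen | COC(=O)[C@]1(C)[C@@H]2C=C[C@@]3(O)CO[C@@H](OC(=O)CC(C)C)[C@@H]4CC[C@@H]1[C@]34C2
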